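Self-condensation takes 2.10 parts of starting complex for each part exchanged in the south-west run at 12.0 min, counting as condensed what the readings no longer show, but 1.28 in the west run at 12.0 min. Condensation goes with [starting complex] squared and exchange with [starting complex][incoming ligand], so their split follows [starting complex]/[incoming ligand]. Dividing that out, with [starting complex] taken midway over those minutes, leaves 3.74 and 4.22, mean 3.98: the selectivity factor, parts condensed per part exchanged at equal concentrations.

| setting | south-west | west | eta | theta |
|---|---|---|---|---|
| starting complex | 0.050 M | 0.050 M | 0.050 M | 0.050 M |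
| incoming ligand | 0.073 M | 0.13 M | 0.0600 M | 0.120 M |
| remark | run made earlier | run made earlier |  |  |
| time |  |  | 80 min | 80 min |

| run | time / min | starting complex / % | complex with three exchanged / % | complex with two exchanged / % | isomer of the product / % | complex with one exchanged / % |
|---|---|---|---|---|---|---|
| south-west | 3.00 | 88.3 | 0 | 0 | 0.2 | 3.0 |
| south-west | 5.00 | 81.8 | 0 | 0.3 | 0.4 | 3.7 |
| south-west | 8.00 | 72.3 | 0.6 | 1.4 | 0.4 | 5.7 |
| south-west | 12.0 | 64.3 | 0.3 | 3.5 | 1.1 | 6.6 |
| south-west | 15.0 | 58.3 | 0 | 4.7 | 1.3 | 7.0 |
| south-west | 25.0 | 44.9 | 0.8 | 7.3 | 3.3 | 6.3 |
| south-west | 40.0 | 32.9 | 2.2 | 11.2 | 2.7 | 7.0 |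
| west | 2.00 | 89.2 | 0 | 0.1 | 0.9 | 3.9 |
| west | 6.00 | 74.6 | 0 | 1.8 | 1.1 | 6.6 |
| west | 12.0 | 58.0 | 0.1 | 7.9 | 1.1 | 9.3 |
| west | 15.0 | 52.3 | 0.9 | 9.6 | 1.6 | 8.9 |
| west | 25.0 | 38.0 | 2.5 | 15.9 | 3.0 | 7.9 |
| west | 30.0 | 33.1 | 3.8 | 17.7 | 4.3 | 7.4 |
| west | 40.0 | 27.3 | 6.3 | 20.4 | 4.3 | 5.4 |

(scatter of a reading: 0.5 percentage points)

* which of these there is most of at the end, counted by the starting complex in it, eta (complex with three exchanged / isomer of the product / starting complex / complex with two exchanged / complex with one exchanged)
* which of these there is most of at the end, counted by the starting complex in it, theta (complex with three exchanged / isomer of the product / starting complex / complex with two exchanged / complex with one exchanged)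
* how much there is at the end of the one of these that leads, in percent of the starting complex charged: eta
* how much there is at the end of the one of these that leads, in percent of the starting complex charged: theta

- percentages count the starting complex that a species holds: one self-condensation product counts as two
- steps thought possible: 2 starting complex -> self-condensation product; starting complex + incoming ligand <-> leaving ligand + complex with one exchanged; complex with one exchanged <-> isomer of the product; complex with three exchanged + incoming ligand <-> leaving ligand + complex with four exchanged; complex with two exchanged + incoming ligand <-> leaving ligand + complex with three exchanged; complex with one exchanged + incoming ligand <-> leaving ligand + complex with two exchanged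

Eta therefore starts at a split of 3.32 and theta at 1.66. How much starting complex outlasts 80 min? The pseudo-first-order exchange constant, scaled from the nearer run, is 0.00959 /min for eta and 0.0179 /min for theta. Integrating both losses with [incoming ligand] held at its charge leaves 16.7% in eta and 10.5% in theta.

And what does the exchanged part hold? Complex with two exchanged made up 48.5% of it at the last south-west reading and 56.0% at the last west one. Carried unchanged to 80 min, as an estimate, the south-west share reckons 14.9% of complex with two exchanged in eta, less than the starting complex reckoned there, and the west share reckons 27.6% in theta, more than the starting complex reckoned there.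

The forecast names the same leaders at other amounts: starting complex at 20% for eta, and complex with two exchanged at 20% for theta, “since its formation roughly balances its loss”.

The flasks give starting complex at 19.1% in eta and complex with two exchanged at 23.2% in theta.

    2 starting complex → self-condensation product (k = 0.330 /M/min)
    starting complex + incoming ligand ⇌ leaving ligand + complex with one exchanged (K = 1.40, k = 0.160 /M/min)
    complex with one exchanged ⇌ isomer of the product (K = 1.10, k = 0.0190 /min)
    complex with three exchanged + incoming ligand ⇌ leaving ligand + complex with four exchanged (K = 0.360, k = 0.0680 /M/min)
    complex with two exchanged + incoming ligand ⇌ leaving ligand + complex with three exchanged (K = 0.660, k = 0.130 /M/min)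
    complex with one exchanged + incoming ligand ⇌ leaving ligand + complex with two exchanged (K = 18.0, k = 0.860 /M/min)

Eta ends with 55.6% condensed against 25.3% exchanged, a split of 2.20. A neighbour of eta charged with 0.030 M of starting complex starts, by the selectivity factor, at 1.99 instead of 3.32, so its final split should scale to 1.32. That neighbour ends with 43.4% condensed against 31.7% exchanged, a split of 1.37, with 24.9% of its starting complex left and 16.8% as complex with two exchanged.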